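## Compounds and numbering

Each half is numbered as in the drimanes, with primes for the second half. Ring A is C1–C5 plus C10 and ring B is C5–C10. C4 carries the two methyl groups, C5 is the ring-fusion CH and C10 the ring-fusion quaternary carbon. The ring alkene is C8=C9, with a methyl on C8 and the bridge carbon C11 on C9; the halves are joined by the C11–C11' bond.

1 2,3-dimethylbenzoic acid · 2 lithium 2-(lithiomethyl)-3-methylbenzoate · 3 bibenzyl diacid · 4 bis(N-methoxy-N-methylamide) · 5 4-bromo-2-methylbut-1-ene · 6 its Grignard reagent · 7 bis(aryl 3-methylbut-3-enyl ketone) · 8 bis-tetralone · 9 methyl iodide · 10 dipotassium bis-dienolate · 11 bis(tributylstannyl) bis-dienolate · 12 (R,R)-bis-dienone · 13 trans-fused diketone · 14 bis-hydrazone · 15 target.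

## Analysis of the target

Target 15 is a C30H50 hydrocarbon built from two identical bicyclic halves joined through the C11–C11' bond of an ethano bridge. Each half is a trans-fused decalin: ring A is saturated and carries the gem-dimethyl group at C4, and ring B holds the tetrasubstituted C8=C9 alkene. There are four stereocentres, C5, C10, C5' and C10', all S. Within a half H-5 and CH3-10 are trans, and the two halves have the same handedness, so the molecule has a C2 axis and is not the meso form. The only reactive groups are the two tetrasubstituted alkenes, which acid would move or draw into cation–olefin chemistry, and the final structure has no heteroatom to help with purification, resolution or directing effects. Two things make the synthesis hard: the quaternary carbon C10 sits directly on a tetrasubstituted alkene carbon, and C10 and C10' are five bonds apart, so one half cannot pass its configuration to the other. The strategy rests on ring B: a quaternary C10, a CH2 opposite to it (C7) and a dialkylated C8=C9 double bond are what an ipso/para dearomatisation leaves of a benzene ring whose C10 bore an acyl carbon (C1).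

## Retrosynthetic reasoning

**C1 and C1' oxygen (15 ⇐ 13).** The last operation is the removal of two carbonyl groups through bis-hydrazone 14 (Wolff–Kishner reduction). The C1 carbonyl is needed earlier, because it makes the arene reducible and fixes where the electrons and the methyl group go. It is removed only after ring B has lost its skipped diene, since hot base would move a 1,4-diene into conjugation and scramble C9.

**C5–H and C5'–H (13 ⇐ 12).** The trans ring fusion is traced back to the trisubstituted C5=C6 alkene of 12. Hydrogen has to arrive on the face opposite to the C10 methyl. The tetrasubstituted C8=C9 alkene, buried between C10 and C11, should stay.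

**C10–CH3 and C10'–CH3 (12 ⇐ 8 + 9).** This is the disconnection that carries the plan. Cutting the angular methyl groups and re-aromatising ring B leads to the flat, achiral bis-tetralone 8. In the forward direction a Birch reduction gives dienolate 10, and methylation at the ipso carbon with 9 creates C10 and leaves C8=C9 and C5=C6 where the arene substituents dictate. One operation on both halves therefore delivers two quaternary centres and both tetrasubstituted alkenes. Since 8 is achiral and the sites are remote, the facial choice has to come from a chiral ligand on the metal that carries the dienolate. A chiral ligand cannot compete with the solvent and the potassium counter-ion in the reduction medium, so the dienolate is moved onto tin (11) and methylated under a chiral Lewis-acid catalyst.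

**C4–C5 and C4'–C5' (8 ⇐ 7).** Ring A is opened at the aryl–C4 bond (Friedel–Crafts cycloalkylation). The aryl–C1 bond is not the one to cut: an acylation as the last ring-forming step would go to the unhindered ortho position and put the carbonyl on the wrong side. With the carbonyl carbon already on the ring, as in 7, the tertiary cation has only one ortho position to attack.

**C1–C2 and C1'–C2' (7 ⇐ 4 + 6; 4 ⇐ 3).** The side chains are attached by ketone synthesis from the bis(N-methoxy-N-methylamide) 4 and the homoallylic Grignard reagent 6, made from bromide 5. Amide 4 comes from diacid 3. This stops cleanly at the ketone and leaves the 1,1-disubstituted alkene ready for the ring closure.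

**C11–C11' (3 ⇐ 1 + 1).** The bridge is the symmetry element of the molecule, so it is cut first in the retrosynthesis and made first in the synthesis. Cutting it divides 3 into two identical molecules of 1. In the forward direction two molecules of the benzylic dianion 2 are joined by oxidative homocoupling in one step. The carboxylate directs lithiation to the ortho methyl group of 1, which decides between the two methyl groups.

## Alternatives that were turned down

**Alternative 1:** Both halves are unzipped completely. C4–C5 and C9–C10 and their primed counterparts are cut, which leads to the acyclic (3S,22S)-diepoxy tetraene-yne A1, in which the future C11–C11' bond is a triple bond. In the forward direction CH3AlCl2 would open each epoxide at C4, the C5=C10 alkene would attack through C5, the C8=C9 alkene would close ring B through C9, and loss of the proton on C9 would give the 3,3'-dihydroxy dienyne A2, with four rings formed at once.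
- For: chair–chair folding gives the trans fusion and the C5/C10 relationship, and the absolute configuration comes from the epoxides, which known catalytic asymmetric oxidations can set. On stereocontrol this plan is stronger than the chosen one, because every stereochemical element rests on established reaction types.
- Against: the terminating alkene is the ene part of an enyne, with C9 attached to an sp carbon, so it is a poor nucleophile. Interrupted cyclisation is likely, and the event must succeed twice in one molecule. A1 needs a stereodefined C30 chain with four E-trisubstituted alkenes and oxidation only at the two ends. A2 carries two hydroxyls and a triple bond that 15 lacks, so two deoxygenations and a selective alkyne saturation follow.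
- Comparison: the operation count would be more than twice that of the chosen route. The chosen route brings the ring carbons pre-assembled in an arene and needs seven steps, at the price of an unproven asymmetric step.

**Alternative 2:** Ring A is cut at C10–C1 and C4–C5 as a [4+2] retron. Ring B comes from 2,6-dimethyl-1,4-benzoquinone A3 and C1–C4 from 4-methylpenta-1,3-diene A4. A binaphthol-derived chiral titanium Lewis acid (from TiCl2(O-i-Pr)2) would give the cis-fused adduct A5 and set C10.
- For: Lewis-acid-catalysed enantioselective quinone Diels–Alder reactions are an established class. Both double bonds of A3 are equivalent and each bears a methyl, so a quaternary C10 forms whichever reacts. Each half would be enantiopure before the halves are joined, so no meso isomer can arise. On precedent for the asymmetric step this plan is ahead of the chosen one.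
- Against: A4 has two methyls on one diene terminus, one necessarily cis, so the reactive s-cis conformer is strained. The diene should be sluggish and prone to acid-induced isomerisation to a more reactive isomer that gives the wrong skeleton. The regiochemistry must also place the CMe2 terminus on C5. A5 is cis-fused and over-oxidised: C5 must be epimerised, the C6 carbonyl and the ring A alkene removed, and the C9 carbonyl turned into the C9–C11 bond and the C8=C9 alkene.
- Comparison: A5 is only one half, and the union of two halves remains to be done. The chosen route makes both halves and the bridge from one aromatic acid in far fewer steps.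

**Alternative 3:** The bridge is raised to an alkyne and cut at C9–C11 and C9'–C11'. Two molecules of the enol triflate A7, made from the enantiopure bicyclic ketone A6, would be coupled with acetylene A8 under Pd(PPh3)4, CuI and an amine base to give the dienyne A9. The triple bond is then saturated.
- For: C5 and C10 are fixed in each half before the union, so there is no meso isomer and no unproven asymmetric step. The plan is convergent, and A6 can enolise only toward C8, so the triflate regiochemistry is unambiguous. On certainty of the stereochemical outcome this is the strongest of the four plans.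
- Against: A6 must first be obtained enantiopure, which costs several steps. Oxidative addition of zerovalent palladium into a tetrasubstituted enol triflate next to a quaternary carbon is slow. A8 must couple twice, in competition with mono-coupling and with oxidative alkyne dimerisation, which would give a four-carbon bridge. Reducing the triple bond of A9 between two conjugated alkenes risks conjugate addition of hydrogen and migration of the ring alkenes.
- Comparison: the chosen route is shorter and starts from cheaper material. If the enantioselection of its key step fails, this alternative is the natural replacement.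

Key step: step 5

Assumption: the sense of induction of the salen–chromium catalyst on this dienolate cannot be predicted with confidence. The enantiomer of the ligand is chosen, by a test on the analogous mono-tetralone, so that it gives the (8aR) configuration. (salen)CrCl denotes chloro[trans-N,N'-bis(3,5-di-tert-butylsalicylidene)cyclohexane-1,2-diaminato]chromium, C36H52ClCrN2O2, a complex of trivalent chromium.

## Route

Step 1
Reactants: 1 2,3-dimethylbenzoic acid (2 equiv; two molecules are joined at their C2 methyl groups)
Product: 3 2,2'-(ethane-1,2-diyl)bis(3-methylbenzoic acid), via lithium 2-(lithiomethyl)-3-methylbenzoate 2 (not isolated)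
Conditions: LiN(i-Pr)2 (2.2 equiv per acid), THF, −78 to 0 °C; I2 (0.5 equiv per acid), −78 °C to rt; aq. HCl
Reagents that add atoms: 2,3-dimethylbenzoic acid 1 (second molecule), Cc1cccc(C(=O)O)c1C
Why: Carboxylate-directed lateral lithiation removes a proton only from the ortho (C2) methyl group, and oxidative homocoupling of benzylic lithium species and carboxylic acid dianions with iodine is a known way to bibenzyls and succinic acids, so two molecules of dianion 2 give one molecule of 3; the coupling has to outrun lactonisation of the transient benzylic iodide, which the low temperature and the excess of anion during the addition favour; no stereocentre is formed.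

Step 2
Reactants: 3 2,2'-(ethane-1,2-diyl)bis(3-methylbenzoic acid)
Product: 4 2,2'-(ethane-1,2-diyl)bis(N-methoxy-N,3-dimethylbenzamide)
Conditions: MeNH(OMe)·HCl (2.4 equiv), EDC·HCl (2.4 equiv), DMAP (cat.), i-Pr2NEt, CH2Cl2, 0 °C to rt
Reagents that add atoms: N,O-dimethylhydroxylamine hydrochloride, CNOC.Cl
Why: Carbodiimide amide coupling of a benzoic acid with only one ortho substituent is routine; the N-methoxy-N-methylamide is chosen because its chelated adduct stops organometallic addition at the ketone stage.

Step 3
Reactants: 4 2,2'-(ethane-1,2-diyl)bis(N-methoxy-N,3-dimethylbenzamide); 5 4-bromo-2-methylbut-1-ene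
Product: 7 1,1'-[ethane-1,2-diylbis(3-methyl-2,1-phenylene)]bis(4-methylpent-4-en-1-one), via (3-methylbut-3-en-1-yl)magnesium bromide 6 (not isolated)
Conditions: 5, Mg, THF, rt; then 4, THF, 0 °C to rt; aq. HCl
Reagents that add atoms: 4-bromo-2-methylbut-1-ene 5 (through its Grignard reagent 6), CC(=C)CCBr
Why: Weinreb ketone synthesis: the magnesium chelate of the tetrahedral adduct survives until the acidic work-up, so no tertiary alcohol forms, and the homoallylic Grignard reagent is structurally unambiguous because its cyclopropylcarbinyl rearrangement is degenerate.

Step 4
Reactants: 7 1,1'-[ethane-1,2-diylbis(3-methyl-2,1-phenylene)]bis(4-methylpent-4-en-1-one)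
Product: 8 8,8'-(ethane-1,2-diyl)bis(4,4,7-trimethyl-3,4-dihydronaphthalen-1(2H)-one)
Conditions: AlCl3 (6 equiv), ClCH2CH2Cl, 0 to 50 °C
Reagents that add atoms: none
Why: Intramolecular Friedel–Crafts cycloalkylation of a γ,δ-unsaturated aryl ketone, a classical tetralone synthesis: the tertiary cation formed from the 1,1-disubstituted alkene attacks the only free position ortho to the acyl group, which is para to the ring methyl and so the least deactivated, and closes the six-membered ring; trapping of the cation by the carbonyl oxygen is reversible, and the product is achiral.

Step 5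
Reactants: 8 8,8'-(ethane-1,2-diyl)bis(4,4,7-trimethyl-3,4-dihydronaphthalen-1(2H)-one); 9 methyl iodide
Product: 12 (8aR,8a'R)-8,8'-(ethane-1,2-diyl)bis(4,4,7,8a-tetramethyl-3,4,6,8a-tetrahydronaphthalen-1(2H)-one), via dipotassium bis-dienolate 10 (not isolated), via bis(tributylstannyl) bis-dienolate 11 (not isolated)
Conditions: K (4.4 equiv), t-BuOH (2.0 equiv), NH3/THF, −78 °C; isoprene; evaporate NH3 and THF; Bu3SnCl (4.2 equiv), toluene, 0 °C; (salen)CrCl (20 mol%, the enantiomer that delivers 8aR,8a'R), CH3I (8 equiv), toluene, 0 °C
Reagents that add atoms: methyl iodide 9, CI
Why: Proposed new method: two-electron reduction of each aryl ketone and protonation at C7 (para to C10) by t-BuOH should give the cross-conjugated potassium dienolate 10, exactly as in the known, racemic Birch reductive alkylation of 1-tetralones; no ring closes. After removal of NH3, Bu3SnCl converts the enolate and the tert-butoxide into the covalent tin dienolate 11 and Bu3SnOt-Bu; unlike an ionic enolate, 11 should be inert to CH3I on its own, which suppresses the racemic background reaction. Exchange of tin for chromium is expected to place each dienolate oxygen on the trivalent chromium centre of the salen complex, whose diamine backbone and tert-butyl groups cover one face of the flat O–C1=C10 unit, so that CH3I attacks C10 from the open face and the catalyst returns with release of Bu3SnI. The closest known reaction type is the Cr(salen)Cl-catalysed enantioselective alkylation of tetrasubstituted tributyltin enolates of cyclic ketones, which has not been shown for a reductively generated dienolate or for two sites in one substrate. Both new stereocentres, C10 and C10', are set by the catalyst alone, because 8 is achiral and the sites are too far apart to influence each other; the two groups the catalyst has to tell apart are the C9 arm, syn to oxygen and carrying C11, and the ring-bound C5 arm. The step needs methylation at C10 and not at C6, C8 or oxygen, which the highest charge density at the enolate carbon and the soft electrophile should secure, and it needs the same face at both sites. Because the sites react independently, most minor-face events end in the separable meso diastereomer, so the enantiomeric purity of the C2 product should exceed the per-site selectivity; a 9:1 preference per site would correspond, by statistics alone, to about 81:18:1 for 12, meso isomer and enantiomer. The alkene positions are fixed by the arene, since the carbon para to C10 is the unsubstituted C7.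

Step 6
Reactants: 12 (8aR,8a'R)-8,8'-(ethane-1,2-diyl)bis(4,4,7,8a-tetramethyl-3,4,6,8a-tetrahydronaphthalen-1(2H)-one)
Product: 13 (4aS,8aS,4a'S,8a'S)-8,8'-(ethane-1,2-diyl)bis(4,4,7,8a-tetramethyl-3,4,4a,5,6,8a-hexahydronaphthalen-1(2H)-one)
Conditions: H2 (4 atm), PtO2 (cat.), EtOAc, rt
Reagents that add atoms: none
Why: Heterogeneous catalytic hydrogenation with syn delivery from the adsorbed face: the β face of C5=C6 carries the C10 methyl and the axial methyl on C4, so both hydrogens should arrive on the α face and place H-5 trans to CH3-10 (5S, as in 4,4,10-trimethyl-Δ5 systems), while the tetrasubstituted C8=C9 alkene between C10 and C11 should not adsorb; platinum in a neutral solvent is chosen because it causes little double-bond migration in the skipped diene and is slow to reduce the hindered carbonyl.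

Step 7
Reactants: 13 (4aS,8aS,4a'S,8a'S)-8,8'-(ethane-1,2-diyl)bis(4,4,7,8a-tetramethyl-3,4,4a,5,6,8a-hexahydronaphthalen-1(2H)-one)
Product: 15 1,2-bis[(4aS,8aS)-2,5,5,8a-tetramethyl-3,4,4a,5,6,7,8,8a-octahydronaphthalen-1-yl]ethane, via bis-hydrazone 14 (not isolated)
Conditions: N2H4·H2O, KOH, diethylene glycol, 130 °C, then 210 °C with removal of water
Reagents that add atoms: none
Why: Wolff–Kishner reduction in its Huang-Minlon form: the hydrazone forms at the C1 carbonyl and base-induced loss of N2 leaves the methylene group; C10 is quaternary and C5 is not α to the carbonyl, so no stereocentre can epimerise, and the isolated tetrasubstituted alkene has no acidic position from which it could migrate.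

## Compound list

1 | 2,3-dimethylbenzoic acid | Cc1cccc(C(=O)O)c1C | starting material
2 | lithium 2-(lithiomethyl)-3-methylbenzoate | Cc1cccc(C(=O)O[Li])c1C[Li] | intermediate
3 | 2,2'-(ethane-1,2-diyl)bis(3-methylbenzoic acid) | Cc1cccc(C(=O)O)c1CCc1c(C)cccc1C(=O)O | intermediate
4 | 2,2'-(ethane-1,2-diyl)bis(N-methoxy-N,3-dimethylbenzamide) | Cc1cccc(C(=O)N(C)OC)c1CCc1c(C)cccc1C(=O)N(C)OC | intermediate
5 | 4-bromo-2-methylbut-1-ene | CC(=C)CCBr | starting material
6 | (3-methylbut-3-en-1-yl)magnesium bromide | CC(=C)CC[Mg]Br | intermediate
7 | 1,1'-[ethane-1,2-diylbis(3-methyl-2,1-phenylene)]bis(4-methylpent-4-en-1-one) | Cc1cccc(C(=O)CCC(C)=C)c1CCc1c(C)cccc1C(=O)CCC(C)=C | intermediate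
8 | 8,8'-(ethane-1,2-diyl)bis(4,4,7-trimethyl-3,4-dihydronaphthalen-1(2H)-one) | O=C1CCC(C)(C)c2ccc(C)c(CCc3c(C)ccc4c3C(=O)CCC4(C)C)c12 | intermediate
9 | methyl iodide | CI | starting material
10 | dipotassium 8,8'-(ethane-1,2-diyl)bis(4,4,7-trimethyl-2,3,4,6-tetrahydronaphthalen-1-olate) | [O-]C1=C2C(CCC3=C(C)CC=C4C3=C([O-])CCC4(C)C)=C(C)CC=C2C(C)(C)CC1.[K+].[K+] | intermediate
11 | 8,8'-(ethane-1,2-diyl)bis[4,4,7-trimethyl-1-(tributylstannyloxy)-2,3,4,6-tetrahydronaphthalene] | CCCC[Sn](CCCC)(CCCC)OC1=C2C(CCC3=C(C)CC=C4C3=C(O[Sn](CCCC)(CCCC)CCCC)CCC4(C)C)=C(C)CC=C2C(C)(C)CC1 | intermediate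
12 | (8aR,8a'R)-8,8'-(ethane-1,2-diyl)bis(4,4,7,8a-tetramethyl-3,4,6,8a-tetrahydronaphthalen-1(2H)-one) | CC1=C(CCC2=C(C)CC=C3C(C)(C)CCC(=O)[C@]23C)[C@@]2(C)C(=O)CCC(C)(C)C2=CC1 | intermediate
13 | (4aS,8aS,4a'S,8a'S)-8,8'-(ethane-1,2-diyl)bis(4,4,7,8a-tetramethyl-3,4,4a,5,6,8a-hexahydronaphthalen-1(2H)-one) | CC1=C(CCC2=C(C)CC[C@H]3C(C)(C)CCC(=O)[C@]23C)[C@@]2(C)C(=O)CCC(C)(C)[C@@H]2CC1 | intermediate
14 | bis-hydrazone of 13 at C1 and C1' | CC1=C(CCC2=C(C)CC[C@H]3C(C)(C)CCC(=NN)[C@]23C)[C@@]2(C)C(=NN)CCC(C)(C)[C@@H]2CC1 | intermediate
15 | 1,2-bis[(4aS,8aS)-2,5,5,8a-tetramethyl-3,4,4a,5,6,7,8,8a-octahydronaphthalen-1-yl]ethane | CC1=C(CCC2=C(C)CC[C@H]3C(C)(C)CCC[C@]23C)[C@@]2(C)CCCC(C)(C)[C@@H]2CC1 | target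

## Step count and least certain steps

Total: 7 steps. Longest linear sequence: 7 steps, from 1.

**Step 5 (key step).** Several processes could fail:
- facial discrimination by the catalyst may be poor on a dienolate whose two arms are both alkenyl, which would lower the enantiomeric purity and raise the share of the meso isomer;
- methylation may stray to C6, C8 or oxygen, because C10 is flanked by fully substituted carbons;
- the carbonyl may be over-reduced in the dissolving-metal stage;
- the dienolate may suffer proton scrambling while the ammonia is removed;
- residual ammonia may poison the Lewis-acidic catalyst.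

The fallback uses known chemistry. It sets out from 8 and comes back at 12. The racemic reductive methylation of 1-tetralones (K, t-BuOH, NH3/THF, −78 °C; LiBr; CH3I) would give 12 together with its enantiomer, (8aS,8a'S)-8,8'-(ethane-1,2-diyl)bis(4,4,7,8a-tetramethyl-3,4,6,8a-tetrahydronaphthalen-1(2H)-one) F1, and the meso isomer, (8aR,8a'S)-8,8'-(ethane-1,2-diyl)bis(4,4,7,8a-tetramethyl-3,4,6,8a-tetrahydronaphthalen-1(2H)-one) F2. The meso isomer is removed by chromatography or crystallisation, and the racemate is resolved by preparative chromatography on a cellulose tris(3,5-dimethylphenylcarbamate) stationary phase. At most a quarter of the material would be 12, but no step is added and 8 is cheap.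

**Step 1.** Lactonisation of the transient ortho-iodomethyl carboxylate to a phthalide may compete with the coupling of the two molecules of 2, and lithiation may be incomplete. The fallback sets out not from 1 but from two purchased compounds and comes back at 4. Methyl 2-bromo-3-methylbenzoate F3 and (E)-1,2-bis(4,4,5,5-tetramethyl-1,3,2-dioxaborolan-2-yl)ethene F4 would undergo a twofold Suzuki–Miyaura coupling (Pd(dppf)Cl2, K2CO3, dioxane/H2O, 90 °C) to dimethyl 2,2'-[(E)-ethene-1,2-diyl]bis(3-methylbenzoate) F5. Hydrogenation (H2, Pd/C, EtOAc) would give dimethyl 2,2'-(ethane-1,2-diyl)bis(3-methylbenzoate) F6, and MeNH(OMe)·HCl with i-PrMgCl in THF at −20 °C would convert the ester groups directly into the amide groups of 4. This costs one step more.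

**Step 4.** The ring to be attacked is deactivated by the ketone and its AlCl3 complex, so loss of a proton from the cation, migration of the alkene into conjugation with the carbonyl and cationic oligomerisation may outrun the ring closure. The fallback sets out from 7 and comes back at 8 without new compounds. Metal-hydride hydrogen-atom transfer (Fe(acac)3, PhSiH3, EtOH, t-BuOOH as terminal oxidant) would generate the same tertiary carbon as a nucleophilic radical. Such a radical is polarity-matched to add ortho to the acyl group, and the resulting cyclohexadienyl radical is oxidised back to the arene.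

**Step 6.** Saturation of an alkene flanked by two quaternary carbons may be slow. The double bond may migrate within the skipped diene, the C1 carbonyl may be partly reduced (which would call for re-oxidation), or hydrogen may be delivered to the wrong face. The fallback sets out from 12 and comes back at 13 without new compounds. Radical hydrogenation by hydrogen-atom transfer (Mn(dpm)3, PhSiH3, t-BuOOH, i-PrOH, rt) adds hydrogen first to C6 and then to the tertiary C5 radical. The second transfer is under product-stability control and should favour the trans-fused decalin, and the tetrasubstituted alkene should react far more slowly.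

**Step 7.** The C1 carbonyl lies between the quaternary C10 and the C9 side chain, so hydrazone formation may be incomplete, and azine formation or reduction to the alcohol may intervene. The fallback sets out from 13 and comes back at 15. Enolisation toward C2, the only possible direction, and triflation (KN(SiMe3)2, PhNTf2, THF, −78 °C) would give the bis(enol triflate), 8,8'-(ethane-1,2-diyl)bis[(4aS,8aS)-4,4,7,8a-tetramethyl-3,4,4a,5,6,8a-hexahydronaphthalen-1-yl] bis(trifluoromethanesulfonate) F7. Palladium-catalysed formate reduction (Pd(OAc)2, PPh3, HCO2H, Bu3N, DMF, 60 °C) would give 1,2-bis[(4aS,8aS)-2,5,5,8a-tetramethyl-3,4,4a,5,6,8a-hexahydronaphthalen-1-yl]ethane F8. Hydrogenation of its disubstituted C1=C2 alkenes with RhCl(PPh3)3 (H2, benzene, rt) would spare the tetrasubstituted alkenes and give 15.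

## Further compounds

F1 | step 5 | (8aS,8a'S)-8,8'-(ethane-1,2-diyl)bis(4,4,7,8a-tetramethyl-3,4,6,8a-tetrahydronaphthalen-1(2H)-one) | CC1=C(CCC2=C(C)CC=C3C(C)(C)CCC(=O)[C@@]23C)[C@]2(C)C(=O)CCC(C)(C)C2=CC1
F2 | step 5 | (8aR,8a'S)-8,8'-(ethane-1,2-diyl)bis(4,4,7,8a-tetramethyl-3,4,6,8a-tetrahydronaphthalen-1(2H)-one) (meso) | CC1=C(CCC2=C(C)CC=C3C(C)(C)CCC(=O)[C@@]23C)[C@@]2(C)C(=O)CCC(C)(C)C2=CC1
F3 | step 1 | methyl 2-bromo-3-methylbenzoate | COC(=O)c1cccc(C)c1Br
F4 | step 1 | (E)-1,2-bis(4,4,5,5-tetramethyl-1,3,2-dioxaborolan-2-yl)ethene | CC1(C)OB(/C=C/B2OC(C)(C)C(C)(C)O2)OC1(C)C
F5 | step 1 | dimethyl 2,2'-[(E)-ethene-1,2-diyl]bis(3-methylbenzoate) | COC(=O)c1cccc(C)c1/C=C/c1c(C)cccc1C(=O)OC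
F6 | step 1 | dimethyl 2,2'-(ethane-1,2-diyl)bis(3-methylbenzoate) | COC(=O)c1cccc(C)c1CCc1c(C)cccc1C(=O)OC
F0 | step 4 | none | none
F0 | step 6 | none | none
F7 | step 7 | 8,8'-(ethane-1,2-diyl)bis[(4aS,8aS)-4,4,7,8a-tetramethyl-3,4,4a,5,6,8a-hexahydronaphthalen-1-yl] bis(trifluoromethanesulfonate) | CC1=C(CCC2=C(C)CC[C@H]3C(C)(C)CC=C(OS(=O)(=O)C(F)(F)F)[C@]23C)[C@@]2(C)C(OS(=O)(=O)C(F)(F)F)=CCC(C)(C)[C@@H]2CC1
F8 | step 7 | 1,2-bis[(4aS,8aS)-2,5,5,8a-tetramethyl-3,4,4a,5,6,8a-hexahydronaphthalen-1-yl]ethane | CC1=C(CCC2=C(C)CC[C@H]3C(C)(C)CC=C[C@]23C)[C@@]2(C)C=CCC(C)(C)[C@@H]2CC1
A1 | alternative 1 | (3S,22S,6E,10E,14E,18E)-2,3:22,23-diepoxy-2,6,10,15,19,23-hexamethyltetracosa-6,10,14,18-tetraen-12-yne | CC1(C)O[C@H]1CC/C(C)=C/CC/C(C)=C/C#C/C=C(C)/CC/C=C(C)/CC[C@@H]1OC1(C)C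
A2 | alternative 1 | 3,3'-dihydroxy-11,11'-didehydro analogue of the target (3S, hydroxyl equatorial in each half) | CC1=C(C#CC2=C(C)CC[C@H]3C(C)(C)[C@@H](O)CC[C@]23C)[C@@]2(C)CC[C@H](O)C(C)(C)[C@@H]2CC1
A3 | alternative 2 | 2,6-dimethyl-1,4-benzoquinone | CC1=CC(=O)C=C(C)C1=O
A4 | alternative 2 | 4-methylpenta-1,3-diene | CC(C)=CC=C
A5 | alternative 2 | cis-2,5,5,8a-tetramethyl-4a,5,8,8a-tetrahydronaphthalene-1,4-dione (C8a configured as C10 of the target) | CC1=CC(=O)[C@@H]2C(C)(C)C=CC[C@]2(C)C1=O
A6 | alternative 3 | (4aS,8aS)-2,5,5,8a-tetramethyloctahydronaphthalen-1(2H)-one (either configuration at C2) | CC1C(=O)[C@@]2(C)CCCC(C)(C)[C@@H]2CC1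
A7 | alternative 3 | (4aS,8aS)-2,5,5,8a-tetramethyl-3,4,4a,5,6,7,8,8a-octahydronaphthalen-1-yl trifluoromethanesulfonate | CC1=C(OS(=O)(=O)C(F)(F)F)[C@@]2(C)CCCC(C)(C)[C@@H]2CC1
A8 | alternative 3 | acetylene | C#C
A9 | alternative 3 | 1,2-bis[(4aS,8aS)-2,5,5,8a-tetramethyl-3,4,4a,5,6,7,8,8a-octahydronaphthalen-1-yl]ethyne | CC1=C(C#CC2=C(C)CC[C@H]3C(C)(C)CCC[C@]23C)[C@@]2(C)CCCC(C)(C)[C@@H]2CC1
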